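## The problem

Locants used throughout: pinane carbons are C1–C7 (C2 is the spiro atom, C6 the CMe2 bridge, C7 the CH2 bridge). Atoms of the chromene part carry primes (O1', C3', C4', C4a', C5'–C8', C8a').

The target is a 3',4'-dihydro-2H-pyran whose C2 is the spiro atom of a pinane and whose C4a'=C8a' bond is the enol ether of a 6',6',8',8'-tetramethylcyclohexene-5',7'-dione (O-alkylated syncarpic acid). The O1'–C2 bond is a tertiary ether on a carbon attached to a cyclobutane. A cation or radical at C2 invites Wagner–Meerwein shift or opening of the four-membered ring, so this bond must be closed in a concerted or anionic way. C1 and C5 come with the terpene and can control C2, because the C6 gem-dimethyl bridge leaves only the C7 face of a trigonal C2 open; the target has O1' on that face. C4' is the hard centre: it lies 1,3 to C2, carries isobutyl cis to C1 across the pyran ring (4'R), and cannot be epimerised once formed. In a [4+2] construction from a 1,1-disubstituted alkene it is decided only by the endo or exo placement of two similar ring branches. The enol ether, the β-alkoxy enone and the pinane do not tolerate strong acid, and a carbonyl at C4' would expose the ring to β-elimination under base.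

The feature that the plan exploits is that C4a' is flanked by two identical carbonyl carbons, C5' and C8a', of a twofold-symmetric trione ring. Any C4'-alkylidene derivative therefore has a carbonyl oxygen cis to each C4' substituent, so an alkenyl group placed on C4' completes a 1-oxatriene (O=C8a'–C4a'=C4'–C3'=C2) whatever the geometry. This oxatriene closes O1'–C2 by electrocyclisation, leaves C4' trigonal, and lets the pinane that has just set C2 set C4' last.

## Retrosynthesis

**9 to 8.** The two C–H bonds at C3' and C4' are removed, giving the spiro 2H-pyran 8. This removes the one stereocentre that no ring-forming step controls while keeping the whole skeleton; cutting a C–C or C–O bond first would bring back the endo/exo problem. The forward step must add hydrogen syn to the C3'=C4' bond from the face of the C3–C4 bridge, away from C1 and the C6 bridge.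

**8 to 7 to 3 + 6.** The O1'–C2 bond is opened by retro-electrocyclisation to oxatriene 7, and the C3'–C4' single bond of 7 is then cut into the vinylogous thioester 3 and the alkenylmagnesium bromide 6. Cutting C2–C3' instead would require a carbonyl at C4' and an equilibrating oxa-Michael closure; cutting both bonds to the pinane at once is the cycloaddition that leaves C4' uncontrolled. The precursors are a 16-carbon achiral electrophile and a 10-carbon nucleophile whose only stereocentres are those of the terpene. The forward step must be a 1,4-addition–elimination at a fully substituted carbon, followed by ring closure under kinetic control from the C7 face.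

**6 to 5 to 4.** The exocyclic C=C bond of bromide 5 is cut back to the carbonyl of (+)-nopinone 4. This is one step from a purchasable ketone that already has C1 and C5 in the required configuration. The double-bond geometry is irrelevant because C2 becomes a ring-closing terminus with two ring substituents.

**3 to 2 to 1.** The isobutyl–C4' bond of 3 is cut to the ketene dithioacetal 2, which comes from syncarpic acid 1 by attaching a one-carbon unit bearing two methylsulfanyl groups. C4' is thus introduced at the oxidation level of a carboxylic acid, so isobutyl and the alkenyl group can be put on by two successive substitutions with no C4' stereocentre at any stage.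

## Roads not taken

**Alternative 1:** the most obvious cut removes C3'–C4' and O1'–C2 together (retro-hetero-Diels–Alder).
- Forward: Knoevenagel condensation of 1 with 3-methylbutanal gives the alkylidene trione A1, which reacts as a 1-oxadiene with (−)-β-pinene A2.
- This takes two steps and should set C2 correctly, since the diene approaches the C7 face.
- C4' is decided only by which ring branch of A2 (C1 or C3) lies under the diene. Nothing distinguishes these strongly, and the less encumbered C3-endo orientation leads to the 4'-epimer A3.
- C4'–H cannot be epimerised, so the route ends in a separation. The chosen plan costs three more steps but derives both C2 and C4' from the facial bias of the pinane.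

**Alternative 2:** cut C2–C3' and O1'–C2 (Kabbe-type spiroannulation).
- Forward: aldol condensation of the acetyl trione A4 with 4, then oxa-Michael closure, gives the spiro chromanone A5. Its C4' carbonyl is then exchanged for isobutyl through an enol triflate and cross-coupling to reach 8.
- The ring closure is the addition of a β-triketone enolate, a good leaving group, so it is reversible under the amine conditions. C2 would be set under thermodynamic control, not by kinetic approach to the C7 face.
- Two more steps are needed, one of which enolises C3' next to that same leaving group (E1cB ring opening).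
- The chosen plan closes the ring irreversibly at low temperature with isobutyl already in place.

**Alternative 3:** cut O1'–C2 alone, as the last bond.
- Forward: conjugate addition of a pin-2-en-10-yl metal to A1, which a chiral copper catalyst could make selective at C4', would give the 2-alkyl trione A6. Markovnikov addition of the enol O–H across C2=C3 would then close the ring.
- The closure needs a cation (or radical) at C2, which is exactly where the pinane rearranges.
- Cation-free variants (iodoetherification, oxymercuration) add oxygen anti to an electrophile that itself takes the open C7 face, which would put O1' syn to C6.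
- What is gained at C4' is lost at C2. The chosen plan makes O1'–C2 by a pericyclic closure and needs no external chiral reagent.

Key step: step 4

Remark: syncarpic acid 1 and (+)-nopinone 4 are taken as purchasable. Bromide 5 is used as its E/Z mixture, since both isomers give the same oxatriene 7.

## Steps

Step 1
Reactants: 1 syncarpic acid (2,2,4,4-tetramethylcyclohexane-1,3,5-trione)
Product: 2 2-[bis(methylsulfanyl)methylidene]-4,4,6,6-tetramethylcyclohexane-1,3,5-trione
Conditions: CS2 (1.2 equiv), K2CO3 (2.5 equiv), DMF, 0 °C; then MeI (2.4 equiv), 0 °C to rt
Reagents that add atoms: carbon disulfide, S=C=S; iodomethane, CI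
Why: Ketene dithioacetal synthesis: the only enolisable carbon of 1 adds to CS2 and the dithiocarboxylate is S-methylated twice; adding CS2 before MeI keeps O-methylation of the enolate from competing.

Step 2
Reactants: 2 2-[bis(methylsulfanyl)methylidene]-4,4,6,6-tetramethylcyclohexane-1,3,5-trione
Product: 3 2,2,4,4-tetramethyl-6-[3-methyl-1-(methylsulfanyl)butylidene]cyclohexane-1,3,5-trione
Conditions: i-BuMgBr (1.1 equiv), CuBr·SMe2 (10 mol %), THF, −78 to −30 °C; then pH 7 buffer
Reagents that add atoms: isobutylmagnesium bromide, CC(C)C[Mg]Br
Why: Copper-catalysed conjugate addition–elimination of a Grignard reagent on an α-oxo ketene dithioacetal; the first adduct is a stabilised trione enolate that should lose methanethiolate only on warming, which guards against a second substitution, and the ring carbonyls are shielded from 1,2-attack by their flanking quaternary carbons.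

Step 3
Reactants: 4 (+)-nopinone, (1R,5S)-6,6-dimethylbicyclo[3.1.1]heptan-2-one
Product: 5 (1R,5S)-2-(bromomethylidene)-6,6-dimethylbicyclo[3.1.1]heptane (E/Z mixture)
Conditions: Ph3P(CH2Br)Br (1.5 equiv), KOt-Bu (1.4 equiv), THF, −78 °C; then 4, −78 °C to rt
Reagents that add atoms: (bromomethyl)triphenylphosphonium bromide, BrC[P+](c1ccccc1)(c1ccccc1)c1ccccc1.[Br-]
Why: Wittig bromomethylenation of the ketone with the ylide Ph3P=CHBr made at low temperature; C1 and C5 are untouched and the geometry of the new double bond does not matter for what follows.

Step 4
Reactants: 3 2,2,4,4-tetramethyl-6-[3-methyl-1-(methylsulfanyl)butylidene]cyclohexane-1,3,5-trione; 5 (1R,5S)-2-(bromomethylidene)-6,6-dimethylbicyclo[3.1.1]heptane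
Product: 8 (1R,2R,5S)-6,6,6',6',8',8'-hexamethyl-4'-(2-methylpropyl)spiro[bicyclo[3.1.1]heptane-2,2'-chromene]-5',7'(6'H,8'H)-dione, via alkenylmagnesium bromide 6 (not isolated), via oxatriene 7 (not isolated)
Conditions: 5, Mg, THF, 45 °C; then 3, CuBr·SMe2 (10 mol %), THF, −78 to 0 °C; pH 7 buffer; rapid filtration through Et3N-deactivated SiO2 at 0 °C, product kept cold
Reagents that add atoms: none
Why: Magnesium insertion into 5 gives 6, which adds under copper catalysis to C4' of the vinylogous thioester 3, and the trione enolate so formed expels methanethiolate on warming to give the tetrasubstituted alkylidene 7. Because the trione ring has identical carbonyls on both sides of C4a', one of them is necessarily cis to the new alkenyl group, so 7 is a 1-oxatriene whatever its geometry. It should close by a thermal disrotatory oxa-6π electrocyclisation (O1' to C2), which forms the six-membered 2H-pyran ring and is driven by relief of allylic strain in the twisted dienone. The closest known reaction types are the stepwise substitution of α-oxo ketene dithioacetals by organocopper reagents and the Knoevenagel/oxa-6π annulation of cyclic 1,3-diones with enals. The only new stereocentre is the spiro atom C2: the carbonyl oxygen should reach the exocyclic carbon from the face of the C7 methylene bridge, away from the C6 gem-dimethyl bridge, as reagents generally do with the exocyclic alkene of β-pinene, which places O1' anti and C3' syn to C6 (2R). The step needs 1,4- over 1,2-addition, which copper and the quaternary carbons next to the ring carbonyls should secure, and kinetic control of the closure, which working at or below 0 °C should secure because the 2H-pyran is not expected to reopen at a useful rate there. C4' stays trigonal, so no configuration has to be controlled at that carbon in this step.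

Step 5
Reactants: 8 (1R,2R,5S)-6,6,6',6',8',8'-hexamethyl-4'-(2-methylpropyl)spiro[bicyclo[3.1.1]heptane-2,2'-chromene]-5',7'(6'H,8'H)-dione
Product: 9 (1R,2R,4'R,5S)-6,6,6',6',8',8'-hexamethyl-4'-(2-methylpropyl)-3',4'-dihydrospiro[bicyclo[3.1.1]heptane-2,2'-chromene]-5',7'(6'H,8'H)-dione (target)
Conditions: H2 (1 atm), 5% Pd/C (palladium on carbon), EtOAc, 0 °C to rt
Reagents that add atoms: none
Why: Heterogeneous syn-hydrogenation of the trisubstituted C3'=C4' bond, the tetrasubstituted push–pull C4a'=C8a' bond and the ketones being inert under these conditions. The catalyst should reach the near-planar pyran from the face of the C3H2–C4H2 bridge, because the other face is covered by C1 with its cyclobutane and by the C6 gem-dimethyl bridge that leans over C3'; hydrogen is then delivered to C4' cis to C3 and isobutyl ends up cis to C1 (4'R).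

## Compound list

1 | syncarpic acid, 2,2,4,4-tetramethylcyclohexane-1,3,5-trione | CC1(C)C(=O)CC(=O)C(C)(C)C1=O | starting material
2 | 2-[bis(methylsulfanyl)methylidene]-4,4,6,6-tetramethylcyclohexane-1,3,5-trione | CSC(SC)=C1C(=O)C(C)(C)C(=O)C(C)(C)C1=O | intermediate
3 | 2,2,4,4-tetramethyl-6-[3-methyl-1-(methylsulfanyl)butylidene]cyclohexane-1,3,5-trione | CSC(CC(C)C)=C1C(=O)C(C)(C)C(=O)C(C)(C)C1=O | intermediate
4 | (+)-nopinone, (1R,5S)-6,6-dimethylbicyclo[3.1.1]heptan-2-one | O=C1CC[C@H]2C[C@@H]1C2(C)C | starting material
5 | (1R,5S)-2-(bromomethylidene)-6,6-dimethylbicyclo[3.1.1]heptane, E/Z mixture | BrC=C1CC[C@H]2C[C@@H]1C2(C)C | intermediate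
6 | {[(1R,5S)-6,6-dimethylbicyclo[3.1.1]heptan-2-ylidene]methyl}magnesium bromide, E/Z mixture | Br[Mg]C=C1CC[C@H]2C[C@@H]1C2(C)C | intermediate
7 | 2-{1-[(1R,5S)-6,6-dimethylbicyclo[3.1.1]heptan-2-ylidene]-4-methylpentan-2-ylidene}-4,4,6,6-tetramethylcyclohexane-1,3,5-trione (oxatriene) | CC(C)CC(C=C1CC[C@H]2C[C@@H]1C2(C)C)=C1C(=O)C(C)(C)C(=O)C(C)(C)C1=O | intermediate
8 | (1R,2R,5S)-6,6,6',6',8',8'-hexamethyl-4'-(2-methylpropyl)spiro[bicyclo[3.1.1]heptane-2,2'-chromene]-5',7'(6'H,8'H)-dione | CC(C)CC1=C[C@@]2(CC[C@H]3C[C@@H]2C3(C)C)OC2=C1C(=O)C(C)(C)C(=O)C2(C)C | intermediate
9 | (1R,2R,4'R,5S)-6,6,6',6',8',8'-hexamethyl-4'-(2-methylpropyl)-3',4'-dihydrospiro[bicyclo[3.1.1]heptane-2,2'-chromene]-5',7'(6'H,8'H)-dione | CC(C)C[C@@H]1C[C@@]2(CC[C@H]3C[C@@H]2C3(C)C)OC2=C1C(=O)C(C)(C)C(=O)C2(C)C | target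

## Step count and least certain steps

Total steps: 5. Longest linear sequence: 4 (steps 1, 2, 4, 5); step 3 is a one-step branch.

**Step 4 (key step).** The most likely failure is proton transfer from the acidic methylene next to C4' of 3 to the basic magnesium reagent, or slow attack at the fully substituted, twisted C4', so that 6 is used up without C–C bond formation. A second risk is loss of the kinetic C2 configuration by reversible ring opening of 8 to 7 on warming. The fallback sets out from 1 and 5 and comes back at 8. Knoevenagel condensation of 1 with 3-methylbutanal (piperidine, CH2Cl2, then dilute acid) gives the trisubstituted alkylidene trione F1, a much less hindered acceptor. Copper-catalysed conjugate addition of 6 (from 5) to it gives the 2-alkyl trione F2, as a mixture at the new sp3 carbon, which does not matter. Dehydrogenation of F2 with TEMPO and PhI(OAc)2 in THF (−78 °C to rt), a known way to turn 2-alkyl β-triketones into their alkylidene derivatives, gives oxatriene 7, which closes to 8.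

**Step 5.** The most likely failure is insufficient facial selectivity, because the two faces differ only through the substituents on C2, one atom away from the reacting bond. Double-bond migration or hydrogenolysis of the allylic C2–O1' bond on palladium is also possible, as is catalyst poisoning by sulfur residues from step 4. The fallback sets out from 1 and comes back at 9. The alkylidene trione F1 (made as in the fallback to step 4) is heated with (−)-β-pinene in toluene. The inverse-demand hetero-Diels–Alder reaction forms both bonds to the pinane at once with O1' on the C7 face, and 9 is separated by chromatography from its 4'-epimer F3. This gives up control of C4' but not of C2.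

**Step 2.** The most likely failure is loss of selectivity for single substitution (a second displacement, or hydride transfer from the isobutyl Grignard reagent), and tautomerisation of 3 to a non-electrophilic dienol during purification. The fallback sets out from 1 and comes back at 8, and uses no organometallic reagent to place isobutyl. Three-component condensation of 1, 3-methylbutanal and thiophenol (proline cat., CH2Cl2) gives the sulfide adduct F4. Chlorination at the trione carbon with N-chlorosuccinimide and dehydrochlorination with Et3N give the phenylsulfanyl alkylidene trione F5, which takes the place of 3 in step 4 and gives 8 with loss of thiophenol.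

**Step 3.** The most likely failure is enolisation of the hindered ketone 4 by the basic, thermally fragile ylide, leading to low conversion. The fallback sets out from 4 and comes back at 8. Boron-Wittig olefination of 4 with bis(pinacolato)borylmethane and LiTMP (lithium 2,2,6,6-tetramethylpiperidide) in THF gives the alkenylboronate F6. Cleavage of the pinacol ester (NaIO4, NH4OAc, aqueous acetone) gives the boronic acid F7. Liebeskind–Srogl coupling of F7 with 3 (Pd2(dba)3, tri(2-furyl)phosphine, CuTC (copper thiophene-2-carboxylate), THF, 40 °C) gives 7 and hence 8 under neutral conditions, with no organomagnesium reagent.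

## Further compounds

F1 | step 4 | 2,2,4,4-tetramethyl-6-(3-methylbutylidene)cyclohexane-1,3,5-trione | CC(C)CC=C1C(=O)C(C)(C)C(=O)C(C)(C)C1=O
F2 | step 4 | 2-{1-[(1R,5S)-6,6-dimethylbicyclo[3.1.1]heptan-2-ylidene]-4-methylpentan-2-yl}-4,4,6,6-tetramethylcyclohexane-1,3,5-trione (both configurations at pentane C2, E/Z mixture) | CC(C)CC(C=C1CC[C@H]2C[C@@H]1C2(C)C)C1C(=O)C(C)(C)C(=O)C(C)(C)C1=O
F3 | step 5 | (1R,2R,4'S,5S)-6,6,6',6',8',8'-hexamethyl-4'-(2-methylpropyl)-3',4'-dihydrospiro[bicyclo[3.1.1]heptane-2,2'-chromene]-5',7'(6'H,8'H)-dione | CC(C)C[C@H]1C[C@@]2(CC[C@H]3C[C@@H]2C3(C)C)OC2=C1C(=O)C(C)(C)C(=O)C2(C)C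
F4 | step 2 | 2,2,4,4-tetramethyl-6-[3-methyl-1-(phenylsulfanyl)butyl]cyclohexane-1,3,5-trione (racemic) | CC(C)CC(Sc1ccccc1)C1C(=O)C(C)(C)C(=O)C(C)(C)C1=O
F5 | step 2 | 2,2,4,4-tetramethyl-6-[3-methyl-1-(phenylsulfanyl)butylidene]cyclohexane-1,3,5-trione | CC(C)CC(Sc1ccccc1)=C1C(=O)C(C)(C)C(=O)C(C)(C)C1=O
F6 | step 3 | 2-{[(1S,5S)-6,6-dimethylbicyclo[3.1.1]heptan-2-ylidene]methyl}-4,4,5,5-tetramethyl-1,3,2-dioxaborolane (E/Z mixture) | CC1(C)OB(C=C2CC[C@H]3C[C@@H]2C3(C)C)OC1(C)C
F7 | step 3 | {[(1S,5S)-6,6-dimethylbicyclo[3.1.1]heptan-2-ylidene]methyl}boronic acid (E/Z mixture) | OB(O)C=C1CC[C@H]2C[C@@H]1C2(C)C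
A1 | alternative 1 | 2,2,4,4-tetramethyl-6-(3-methylbutylidene)cyclohexane-1,3,5-trione | CC(C)CC=C1C(=O)C(C)(C)C(=O)C(C)(C)C1=O
A2 | alternative 1 | (−)-β-pinene, (1S,5S)-6,6-dimethyl-2-methylidenebicyclo[3.1.1]heptane | C=C1CC[C@H]2C[C@@H]1C2(C)C
A3 | alternative 1 | (1R,2R,4'S,5S)-6,6,6',6',8',8'-hexamethyl-4'-(2-methylpropyl)-3',4'-dihydrospiro[bicyclo[3.1.1]heptane-2,2'-chromene]-5',7'(6'H,8'H)-dione | CC(C)C[C@H]1C[C@@]2(CC[C@H]3C[C@@H]2C3(C)C)OC2=C1C(=O)C(C)(C)C(=O)C2(C)C
A4 | alternative 2 | 2-acetyl-4,4,6,6-tetramethylcyclohexane-1,3,5-trione | CC(=O)C1C(=O)C(C)(C)C(=O)C(C)(C)C1=O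
A5 | alternative 2 | (1R,2R,5S)-6,6,6',6',8',8'-hexamethylspiro[bicyclo[3.1.1]heptane-2,2'-chromene]-4',5',7'(3'H,6'H,8'H)-trione | O=C1C[C@@]2(CC[C@H]3C[C@@H]2C3(C)C)OC2=C1C(=O)C(C)(C)C(=O)C2(C)C
A6 | alternative 3 | 2-{(2R)-1-[(1R,5S)-6,6-dimethylbicyclo[3.1.1]hept-2-en-2-yl]-4-methylpentan-2-yl}-4,4,6,6-tetramethylcyclohexane-1,3,5-trione | CC(C)C[C@H](CC1=CC[C@H]2C[C@@H]1C2(C)C)C1C(=O)C(C)(C)C(=O)C(C)(C)C1=O
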